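**Retrosynthetic overview**

1. Rings B and C (the two tetramethylcyclohexanetrione rings; atoms T1 enol carbon, T2 carbon bearing the benzylic methine, T3 C=O, T4 CMe2, T5 C=O, T6 CMe2) are each cut at T1–T2 and T5–T6, which leaves an arm ArCH(iPr)CH2C(=O)CMe2CO2Me (T2 to T5) and an isobutyryl unit (T1, T6).
2. The isobutyryl units are stored as aryl esters on the oxygens of ring A in tris(isobutyrate) 10; one base treatment moves them from O to T2 and closes both rings by Dieckmann condensation (four C–C bonds), ending directly at unprotected 13.
3. Enabling feature: each arm-bearing carbon of ring A (A-3, A-5) has a phenolic oxygen on both ortho carbons, so an ester carbonyl reaches the arm CH2 (T2) through a six-membered transition state; T4 is already quaternary, so carbanions can form only at T2 and at the isobutyryl methine (future T6).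
4. 10 comes from bis-lactone 6 by opening both aryl lactones with the enolate of methyl isobutyrate (T3–T4 bonds) and O-acylation; 6, carrying both stereocentres, comes from isobutyrylphloroglucinol 3 and ynal 5 by a double enantioselective carbene-catalysed annulation.
5. Ring order: ring A is bought; two temporary δ-lactone rings are formed in step 3 and opened in step 4; rings B and C are formed together in step 6.

Key step: step 6

Remarks on the chemistry (assumptions):
- Ring A is numbered A-1 (carbon bearing the isobutyryl ketone) to A-6, with oxygens O-2, O-4 and O-6 and the arms on A-3 and A-5. The lactone rings of 6 are assumed to close on O-4 and O-6; any other pair of oxygens gives a regioisomeric bis-lactone that is opened to the same 8 in step 4.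
- In step 6 any two of the three ester groups can serve the two arms; 11 and 12 are drawn with the unused ester on O-2.
- 8 is written as the open triphenol; its hemiketal ring-chain tautomers react through this form in step 5.

**Step 1**
Reactants: 1 phloroglucinol; 2 isobutyryl chloride
Product: 3 isobutyrylphloroglucinol [2-methyl-1-(2,4,6-trihydroxyphenyl)propan-1-one]
Conditions: AlCl3 (4 equiv), PhNO2, rt → 65 °C; then ice/aq. HCl
Reagents that add atoms: none
Why: Friedel–Crafts C-acylation of the electron-rich triphenol should stop after one acyl group because the AlCl3-chelated ketone deactivates the ring; no stereocentre is formed.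

**Step 2**
Reactants: 4 3-methylbut-1-yne
Product: 5 4-methylpent-2-ynal
Conditions: n-BuLi (1.0 equiv), THF, −40 °C; DMF (2 equiv), −40 → 20 °C; poured into cold aq. KH2PO4/MTBE
Reagents that add atoms: N,N-dimethylformamide, CN(C)C=O
Why: Formylation of a lithium acetylide with DMF, with a buffered reverse quench so that liberated dimethylamine does not add to the ynal; no stereocentre is formed.

**Step 3**
Reactants: 3 isobutyrylphloroglucinol; 5 4-methylpent-2-ynal (3 equiv)
Product: 6 (4R,10R)-5-hydroxy-6-isobutyryl-4,10-diisopropyl-3,4,9,10-tetrahydro-2H,8H-benzo[1,2-b:3,4-b']dipyran-2,8-dione (bis-lactone; each ring a 4-isopropyl-3,4-dihydrocoumarin)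
Conditions: aminoindanol-derived chiral triazolium salt 2-mesityl-5a,10b-dihydro-4H,6H-indeno[2,1-b][1,2,4]triazolo[4,3-d][1,4]oxazin-2-ium chloride (enantiomer that leads to 4R, 20 mol %), toluene–THF, 40 °C, no added base
Reagents that add atoms: none
Why: Carbene-catalysed annulation of an ynal with a phenolic enol, in which 5 becomes an α,β-unsaturated acyl azolium that is attacked by a free ring carbon of 3 (O-acylation then Claisen-type [3,3] shift, or direct Michael addition) and then lactonizes to release the catalyst, once at each free ring carbon; each new centre is set by the catalyst, which shields one face of the acyl azolium, so two independent events should give mainly the R,R bis-lactone and divert mismatched material into a separable meso diastereomer.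

**Step 4**
Reactants: 6 bis-lactone; 7 methyl isobutyrate (6 equiv)
Product: 8 dimethyl (5R,5'R)-5,5'-(2,4,6-trihydroxy-5-isobutyryl-1,3-phenylene)bis(2,2,6-trimethyl-3-oxoheptanoate)
Conditions: 7 (6 equiv), LiN(i-Pr)2 (5.5 equiv), THF, −78 °C; then 6, −78 → −40 °C; AcOH, −78 °C; pH 6 buffer; used crude
Reagents that add atoms: none
Why: Crossed Claisen acylation of a fully substituted lithium ester enolate by an aryl lactone, in which aryloxide leaves readily and the new ketone, flanked by a quaternary carbon, resists a second addition; the benzylic stereocentres carry no acidic hydrogen and are untouched.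

**Step 5**
Reactants: 8 triphenol bis(β-keto ester); 9 isobutyric anhydride (4 equiv)
Product: 10 dimethyl (5R,5'R)-5,5'-[2,4,6-tris(isobutyryloxy)-5-isobutyryl-1,3-phenylene]bis(2,2,6-trimethyl-3-oxoheptanoate), the tris(O-isobutyrate) of 8
Conditions: 9 (4 equiv), DMAP (0.2 equiv), pyridine, 0 °C → rt
Reagents that add atoms: none
Why: DMAP-catalysed O-acylation of phenols by an anhydride, in which each of the three phenolic oxygens takes one isobutyryl group from one molecule of 9 (three molecules of 9 are consumed and three molecules of isobutyric acid are released), the hemiketal tautomers of 8 drain through the open triphenol and pyridine is too weak a base to enolize the arm ketones; no stereocentre is affected.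

**Step 6**
Reactants: 10 tris(isobutyrate)
Product: 13 (R,R)-myrtucommulone A, via bis(1,3-diketone) monoester 11 (not isolated), via myrtucommulone A O-2 isobutyrate 12 (not isolated)
Conditions: LiN(i-Pr)2 (2.2 equiv), THF, −78 → −20 °C; LiN(i-Pr)2 (5 equiv), −78 → 0 °C; MeOH, 0 °C; 1 M HCl, 0 °C
Reagents that add atoms: none
Why: Proposed new method: the first portion of LiN(i-Pr)2 should give the T2 methylene enolate of each arm, which attacks the carbonyl of a neighbouring aryl isobutyrate through a six-membered cyclic tetrahedral intermediate (a 2-oxidochroman) and expels phenoxide, forming T1–T2; the closest known reaction is the Baker–Venkataraman O→C acyl shift, here with an sp3 benzylic carbon in place of the aryl-ketone carbon in the tether and the enolate carbonyl outside the forming ring. The second portion of LiN(i-Pr)2 should convert each resulting 1,3-diketone (11) into its dianion, whose isobutyryl carbanion (T6) attacks the methyl ester carbon (T5) and expels methoxide, forming T5–T6; the closest known reaction is the acylation of a 1,3-diketone dianion by an ester, run here intramolecularly as a Dieckmann condensation. Each trione ring is closed by this 6-exo-trig acyl substitution, helped by the two gem-dimethyl groups and made irreversible by the acidic triketonate product. No stereocentre is created (T2 ends as an enol carbon), and the two benzylic centres, which have no acidic hydrogen, should be carried through unchanged at or below 0 °C. The step needs C- over O-acylation and the right carbanions: the ortho ester tether gives a six-membered transition state only for C-attack (O-attack would need eight), T2 is the only enolizable carbon of the arm, and the competing ring-ketone and ester α-hydrogens are tertiary and more hindered than the arm CH2. LiOMe from the ring closures and the methanol quench should remove the unused third isobutyrate of 12, an active ester of an acyl-stabilized phenoxide.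

**Compound list**

1 | phloroglucinol (benzene-1,3,5-triol) | Oc1cc(O)cc(O)c1 | starting material
2 | isobutyryl chloride | CC(C)C(Cl)=O | starting material
3 | isobutyrylphloroglucinol | CC(C)C(=O)c1c(O)cc(O)cc1O | intermediate
4 | 3-methylbut-1-yne | CC(C)C#C | starting material
5 | 4-methylpent-2-ynal | CC(C)C#CC=O | intermediate
6 | (4R,10R)-bis-lactone, lactones on O-4 and O-6, O-2 free | CC(C)C(=O)c1c(O)c2c(OC(=O)C[C@@H]2C(C)C)c3c1OC(=O)C[C@@H]3C(C)C | intermediate
7 | methyl isobutyrate | COC(=O)C(C)C | starting material
8 | dimethyl (5R,5'R)-5,5'-(2,4,6-trihydroxy-5-isobutyryl-1,3-phenylene)bis(2,2,6-trimethyl-3-oxoheptanoate) | CC(C)C(=O)c1c(O)c([C@H](CC(=O)C(C)(C)C(=O)OC)C(C)C)c(O)c([C@H](CC(=O)C(C)(C)C(=O)OC)C(C)C)c1O | intermediate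
9 | isobutyric anhydride (2-methylpropanoic anhydride) | CC(C)C(=O)OC(=O)C(C)C | starting material
10 | tris(O-isobutyrate) of 8 (R,R) | CC(C)C(=O)c1c(OC(=O)C(C)C)c([C@H](CC(=O)C(C)(C)C(=O)OC)C(C)C)c(OC(=O)C(C)C)c([C@H](CC(=O)C(C)(C)C(=O)OC)C(C)C)c1OC(=O)C(C)C | intermediate
11 | bis(1,3-diketone): both arm CH2 carbons C-isobutyrylated, O-4 and O-6 free, O-2 isobutyrate left; benzylic configuration as in 10, diketone carbons epimerizable; lithium salt in the flask | CC(C)C(=O)c1c(OC(=O)C(C)C)c([C@H](C(C(=O)C(C)C)C(=O)C(C)(C)C(=O)OC)C(C)C)c(O)c([C@H](C(C(=O)C(C)C)C(=O)C(C)(C)C(=O)OC)C(C)C)c1O | intermediate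
12 | (R,R)-myrtucommulone A O-2 isobutyrate; lithium salt in the flask | CC(C)C(=O)c1c(OC(=O)C(C)C)c([C@H](C2=C(O)C(C)(C)C(=O)C(C)(C)C2=O)C(C)C)c(O)c([C@H](C2=C(O)C(C)(C)C(=O)C(C)(C)C2=O)C(C)C)c1O | intermediate
13 | (R,R)-myrtucommulone A: 2,2'-{(2,4,6-trihydroxy-5-isobutyryl-1,3-phenylene)bis[(1R)-2-methylpropane-1,1-diyl]}bis(3-hydroxy-4,4,6,6-tetramethylcyclohex-2-ene-1,5-dione) | CC(C)C(=O)c1c(O)c([C@H](C2=C(O)C(C)(C)C(=O)C(C)(C)C2=O)C(C)C)c(O)c([C@H](C2=C(O)C(C)(C)C(=O)C(C)(C)C2=O)C(C)C)c1O | target

**Step count and risks**

Total step count: 6. Longest linear sequence: 5 (steps 1, 3, 4, 5, 6).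

Steps most likely to fail:

1. Step 6. The cascade may stall after the O→C acyl shift if the tertiary isobutyryl C–H of the hindered diketonate is not removed. Base may instead enolize the unused aryl ester or the ring ketone, leading to ketene loss or a misdirected acyl shift. The finished arms may also ionize reversibly (phenoxide-assisted loss of the triketonate, a retro-Michael process), which would erode configuration. The fallback sets out from 3 and comes back at 13, with the trione rings brought in ready-made. Commercial syncarpic acid (4,4,6,6-tetramethylcyclohexane-1,3,5-trione) and isobutyraldehyde are condensed (Knoevenagel; piperidine cat., CH2Cl2, then dilute HCl) to isobutylidene syncarpic acid F1. Compound 3 is then alkylated at both free ring carbons by F1 (2.1 equiv) in a catalytic enantioselective Friedel–Crafts-type Michael addition (chiral aluminium lithium bis(binaphtholate) catalyst, AlLi(C20H12O2)2, antipode leading to R,R; THF, −20 °C), and the meso diastereomer is removed to leave 13.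

2. Step 3. O-acylation of the phenol by the acyl azolium (redox esterification) may outrun C–C bond formation, the second annulation on the less nucleophilic mono-lactone may stall, and facial control may be weaker for the isopropyl-substituted acyl azolium. The fallback sets out from 3 and comes back at 6, forming the C–C bonds by iminium catalysis at the aldehyde oxidation level. Compound 3 and commercial (E)-4-methylpent-2-enal (2.5 equiv) with diphenylprolinol trimethylsilyl ether (antipode giving R, 20 mol %) and benzoic acid (cat.) in CH2Cl2 should give, after Friedel–Crafts-type Michael addition and hemiacetal closure, the bis-lactol F2. F2 is oxidized to 6 with Ag2CO3 on Celite (toluene, 80 °C).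

3. Step 4. The hindered, strongly basic tertiary enolate may enolize the lactone or the product ketone instead of adding, and the triphenol may cyclize and dehydrate through its hemiketal forms on isolation. The fallback sets out from 6 and comes back at 10, building the quaternary carbons after the Claisen step. The lactones are opened with the unhindered lithium enolate of methyl acetate (LiN(i-Pr)2, THF, −78 °C; the acidic product is protected as its enolate) to the triphenol bis(β-keto ester) F3. F3 is O-acylated crude (9, DMAP, pyridine) to its tris(isobutyrate) F4. Both active methylenes of F4 are then dimethylated (MeI, K2CO3, acetone) to give 10.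

**Further compounds**

F1 | step 6 | isobutylidene syncarpic acid [4,4,6,6-tetramethyl-2-(2-methylpropylidene)cyclohexane-1,3,5-trione] | CC(C)C=C1C(=O)C(C)(C)C(=O)C(C)(C)C1=O
F2 | step 3 | bis-lactol corresponding to 6 (2,8-dihydroxy, (4R,10R), anomeric centres undefined) | CC(C)C(=O)c1c(O)c2c(OC(O)C[C@@H]2C(C)C)c3c1OC(O)C[C@@H]3C(C)C
F3 | step 4 | dimethyl (5R,5'R)-5,5'-(2,4,6-trihydroxy-5-isobutyryl-1,3-phenylene)bis(6-methyl-3-oxoheptanoate) | CC(C)C(=O)c1c(O)c([C@H](CC(=O)CC(=O)OC)C(C)C)c(O)c([C@H](CC(=O)CC(=O)OC)C(C)C)c1O
F4 | step 4 | tris(O-isobutyrate) of F3 | CC(C)C(=O)c1c(OC(=O)C(C)C)c([C@H](CC(=O)CC(=O)OC)C(C)C)c(OC(=O)C(C)C)c([C@H](CC(=O)CC(=O)OC)C(C)C)c1OC(=O)C(C)C
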